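The cyclohexenone is cut at two ring bonds, C4–C5 (CH2 to carbinol carbon) and C2=C3 (enone alkene), so a two-carbon unit is stitched between a ketone carbon and a vinyl carbon. The key step does this in one flask: hydroxyl-directed allylboration of an acyclic β-hydroxy ketone bearing a vinyl carbinol, then ring-closing metathesis. It exploits the 1,3-relation of ring carbonyl C1 and carbinol C5: held at the alcohol level, C1 is a sacrificial stereocentre that delivers allyl to one face of the C5 ketone and carries the vinyl partner. The side-chain C2' carbonyl is likewise a carbinol of either configuration; a final double oxidation erases both.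

Key step: step 5

Remark: (R)-2-vinyloxirane (5) and diisopropyl allylboronate (11) are taken as commercial; the silyloxy/hydroxy-bearing side-chain carbon of 7–10 and 12–16 is carried as an epimer mixture because it becomes the side-chain ketone.

Step 1
Reactants: 1 (9Z,12Z)-octadeca-9,12-dien-1-ol (linoleyl alcohol)
Product: 2 (9Z,12Z)-octadeca-9,12-dienal
Conditions: Dess–Martin periodinane (1.2 equiv), CH2Cl2, 0 °C → rt
Reagents that add atoms: none
Why: Dess–Martin oxidation should convert the primary alcohol to the aldehyde under neutral, non-aqueous conditions that leave the skipped (Z,Z)-diene untouched and cannot over-oxidize.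

Step 2
Reactants: 2 (9Z,12Z)-octadeca-9,12-dienal
Product: 3 2-[(8Z,11Z)-heptadeca-8,11-dien-1-yl]oxirane (racemic)
Conditions: Me3S+ I− (1.3 equiv), n-BuLi (1.25 equiv), THF, −10 °C; then 2, −10 °C → rt
Reagents that add atoms: trimethylsulfonium iodide C[S+](C)C.[I-]
Why: Corey–Chaykovsky epoxidation: dimethylsulfonium methylide adds to the aldehyde and the betaine closes to the terminal epoxide; the new centre is deliberately left racemic because it ends as the side-chain ketone.

Step 3
Reactants: 4 2-(tert-butyldimethylsilyl)-1,3-dithiane; 3 2-[(8Z,11Z)-heptadeca-8,11-dien-1-yl]oxirane; 5 (R)-2-vinyloxirane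
Product: 9 (2S)-1-{2-[(10Z,13Z)-2-(tert-butyldimethylsilyloxy)nonadeca-10,13-dien-1-yl]-1,3-dithian-2-yl}but-3-en-2-ol (both epimers at the silyloxy carbon), via lithiated silyl dithiane 6 (not isolated), via lithium alkoxide 7 (not isolated), via silyl-migrated lithiodithiane 8 (not isolated)
Conditions: t-BuLi (1.05 equiv), Et2O, −78 → −45 °C; 3, −78 → −25 °C; then HMPA, 5 (1.2 equiv), −78 → 0 °C; aq NH4Cl
Reagents that add atoms: none
Why: Three-component dithiane linchpin coupling (anion relay): lithiated 4 opens epoxide 3 at CH2, HMPA triggers a 1,4-Brook silyl shift from carbon to oxygen that protects the chain carbinol and regenerates a dithiane anion, and this anion opens 5 at its terminal CH2 without touching the stereocentre, leaving the (S)-allylic alcohol free.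

Step 4
Reactants: 9 (2S)-1-{2-[(10Z,13Z)-2-(tert-butyldimethylsilyloxy)nonadeca-10,13-dien-1-yl]-1,3-dithian-2-yl}but-3-en-2-ol
Product: 10 (3S,15Z,18Z)-7-(tert-butyldimethylsilyloxy)-3-hydroxytetracosa-1,15,18-trien-5-one (C7 epimers)
Conditions: MeI (10 equiv), CaCO3 (5 equiv), MeCN–H2O 9:1, 45 °C
Reagents that add atoms: water O
Why: Alkylative dithiane hydrolysis (S-methylation, then hydrolysis with CaCO3 as acid scavenger) should unmask the ketone without oxidant or strong acid, so the skipped diene, the TBS ether and the β-hydroxy ketone survive.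

Step 5
Reactants: 10 (3S,15Z,18Z)-7-(tert-butyldimethylsilyloxy)-3-hydroxytetracosa-1,15,18-trien-5-one; 11 diisopropyl allylboronate
Product: 15 (1R,3S)-1-[(10Z,13Z)-2-(tert-butyldimethylsilyloxy)nonadeca-10,13-dien-1-yl]cyclohex-4-ene-1,3-diol (trans-diol; side-chain C2' epimers), via mixed allylboronate 12 (not isolated), via cyclic borate 13 (not isolated), via triene diol 14 (not isolated)
Conditions: 11 (1.1 equiv), 4 Å MS, CH2Cl2, −78 °C → rt; then pinacol (1.5 equiv), dilution to 5 mM, Grubbs II (3 mol %), rt → 40 °C, same flask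
Reagents that add atoms: none
Why: The free C3–OH of 10 exchanges onto boron (12), the ketone oxygen then binds the same boron and the allyl group is transferred through a chair Zimmerman–Traxler transition state fused to the chelate ring to give cyclic borate 13; pinacol releases diol 14 and the Ru carbene joins the allyl CH to the vinyl CH with loss of ethene. The closest known reactions are the hydroxyl-directed allylboration of β-hydroxy ketones and diene ring-closing metathesis to cyclohexenols. The six-membered ring is closed by metathesis between two terminal alkenes, the C–C bond to the carbinol carbon having been made by γ-attack of the allyl group delivered from the O-bound boron. The new quaternary carbinol is controlled by the (S)-C3 carbinol: in the bicyclic chair–chair transition state the vinyl group and the side-chain arm are equatorial and the allyl group arrives axially, so the tertiary OH should end trans to the allylic OH on the ring (1R in 15, S in the target). The step needs π-facial selectivity, secured by the covalent O–B tether at low temperature, and selectivity of the Ru carbene for the terminal alkenes over the internal Z-alkenes, secured by fast six-ring closure at high dilution.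

Step 6
Reactants: 15 (1R,3S)-1-[(10Z,13Z)-2-(tert-butyldimethylsilyloxy)nonadeca-10,13-dien-1-yl]cyclohex-4-ene-1,3-diol
Product: 16 (1S,3S)-1-[(10Z,13Z)-2-hydroxynonadeca-10,13-dien-1-yl]cyclohex-4-ene-1,3-diol (side-chain C2' epimers)
Conditions: TBAF (1.5 equiv), THF, 0 °C → rt
Reagents that add atoms: none
Why: Fluoride-mediated desilylation should remove the secondary TBS ether; no carbonyl is present at this stage, so the basic fluoride cannot cause elimination or retro-aldol cleavage.

Step 7
Reactants: 16 (1S,3S)-1-[(10Z,13Z)-2-hydroxynonadeca-10,13-dien-1-yl]cyclohex-4-ene-1,3-diol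
Product: 17 (5S)-5-hydroxy-5-[(10Z,13Z)-2-oxononadeca-10,13-dien-1-yl]cyclohex-2-en-1-one (CNP0252404.1)
Conditions: Dess–Martin periodinane (3 equiv), pyridine (6 equiv), CH2Cl2, 0 °C → rt; brief Na2S2O3/NaHCO3 wash
Reagents that add atoms: none
Why: Buffered Dess–Martin oxidation should convert both secondary alcohols (the allylic ring carbinol and either epimer of the side-chain carbinol) into ketones, erasing the two auxiliary centres, while the tertiary alcohol cannot be oxidized and keeps its configuration.

Compound list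
1 | (9Z,12Z)-octadeca-9,12-dien-1-ol | CCCCC/C=C\C/C=C\CCCCCCCCO | starting material
2 | (9Z,12Z)-octadeca-9,12-dienal | CCCCC/C=C\C/C=C\CCCCCCCC=O | intermediate
3 | 2-[(8Z,11Z)-heptadeca-8,11-dien-1-yl]oxirane (racemic) | CCCCC/C=C\C/C=C\CCCCCCCC1CO1 | intermediate
4 | 2-(tert-butyldimethylsilyl)-1,3-dithiane | CC(C)(C)[Si](C)(C)C1SCCCS1 | starting material
5 | (R)-2-vinyloxirane | C=C[C@@H]1CO1 | starting material
6 | 2-lithio-2-(tert-butyldimethylsilyl)-1,3-dithiane | [Li]C1([Si](C)(C)C(C)(C)C)SCCCS1 | intermediate
7 | lithium (10Z,13Z)-1-[2-(tert-butyldimethylsilyl)-1,3-dithian-2-yl]nonadeca-10,13-dien-2-olate | [Li]OC(CC1([Si](C)(C)C(C)(C)C)SCCCS1)CCCCCCC/C=C\C/C=C\CCCCC | intermediate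
8 | 2-lithio-2-[(10Z,13Z)-2-(tert-butyldimethylsilyloxy)nonadeca-10,13-dien-1-yl]-1,3-dithiane | [Li]C1(CC(O[Si](C)(C)C(C)(C)C)CCCCCCC/C=C\C/C=C\CCCCC)SCCCS1 | intermediate
9 | (2S)-1-{2-[(10Z,13Z)-2-(tert-butyldimethylsilyloxy)nonadeca-10,13-dien-1-yl]-1,3-dithian-2-yl}but-3-en-2-ol | C=C[C@@H](O)CC1(CC(O[Si](C)(C)C(C)(C)C)CCCCCCC/C=C\C/C=C\CCCCC)SCCCS1 | intermediate
10 | (3S,15Z,18Z)-7-(tert-butyldimethylsilyloxy)-3-hydroxytetracosa-1,15,18-trien-5-one | C=C[C@@H](O)CC(=O)CC(O[Si](C)(C)C(C)(C)C)CCCCCCC/C=C\C/C=C\CCCCC | intermediate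
11 | diisopropyl allylboronate | C=CCB(OC(C)C)OC(C)C | starting material
12 | mixed isopropyl allylboronate of 10 at O3 (3S) | C=CCB(OC(C)C)O[C@H](C=C)CC(=O)CC(O[Si](C)(C)C(C)(C)C)CCCCCCC/C=C\C/C=C\CCCCC | intermediate
13 | (4S,6R)-6-allyl-6-[(10Z,13Z)-2-(tert-butyldimethylsilyloxy)nonadeca-10,13-dien-1-yl]-2-isopropoxy-4-vinyl-1,3,2-dioxaborinane | CC(C)OB1O[C@H](C=C)C[C@](CC=C)(CC(O[Si](C)(C)C(C)(C)C)CCCCCCC/C=C\C/C=C\CCCCC)O1 | intermediate
14 | (3S,5R,15Z,18Z)-5-allyl-7-(tert-butyldimethylsilyloxy)tetracosa-1,15,18-triene-3,5-diol | C=C[C@@H](O)C[C@](O)(CC=C)CC(O[Si](C)(C)C(C)(C)C)CCCCCCC/C=C\C/C=C\CCCCC | intermediate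
15 | (1R,3S)-1-[(10Z,13Z)-2-(tert-butyldimethylsilyloxy)nonadeca-10,13-dien-1-yl]cyclohex-4-ene-1,3-diol | O[C@@H]1C=CC[C@](O)(CC(O[Si](C)(C)C(C)(C)C)CCCCCCC/C=C\C/C=C\CCCCC)C1 | intermediate
16 | (1S,3S)-1-[(10Z,13Z)-2-hydroxynonadeca-10,13-dien-1-yl]cyclohex-4-ene-1,3-diol | O[C@@H]1C=CC[C@](O)(CC(O)CCCCCCC/C=C\C/C=C\CCCCC)C1 | intermediate
17 | (5S)-5-hydroxy-5-[(10Z,13Z)-2-oxononadeca-10,13-dien-1-yl]cyclohex-2-en-1-one | CCCCC/C=C\C/C=C\CCCCCCCC(=O)C[C@@]1(O)CC=CC(=O)C1 | target

Total step count: 7. Longest linear sequence: 7 steps (1 → 2 → 3 → 9 → 10 → 15 → 16 → 17).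

Steps most likely to fail

Step 5. An untethered, bimolecular allylboration may compete with delivery through the O–B tether and erode the facial selectivity, and in the second stage the Ru carbene may engage the internal Z-alkenes. The fallback sets out from 10: silylation of the free hydroxyl with allylchlorodimethylsilane and imidazole should give (3S,15Z,18Z)-3-[allyl(dimethyl)silyloxy]-7-(tert-butyldimethylsilyloxy)tetracosa-1,15,18-trien-5-one F1. A Lewis acid (SnCl4, CH2Cl2, −78 °C) then triggers an intramolecular Hosomi–Sakurai allyl transfer through the covalent Si–O tether, which is expected to have the same facial sense. Aqueous work-up hydrolyses the silicon residue and the route is rejoined at 14, which is isolated, checked for diastereomeric purity and cyclized in a separate flask (Grubbs first-generation catalyst, high dilution) to 15.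

Step 3. The hindered lithiodithiane 8 may attack the vinyl epoxide in the SN2' sense under the HMPA conditions, and the Brook migration may be incomplete. The fallback sets out from 8, generated as in step 3: (S)-epichlorohydrin is added in place of 5, and attack at the epoxide CH2 gives lithium (2S)-1-chloro-3-{2-[(10Z,13Z)-2-(tert-butyldimethylsilyloxy)nonadeca-10,13-dien-1-yl]-1,3-dithian-2-yl}propan-2-olate F2. This closes on warming to (2S)-2-({2-[(10Z,13Z)-2-(tert-butyldimethylsilyloxy)nonadeca-10,13-dien-1-yl]-1,3-dithian-2-yl}methyl)oxirane F3. Excess dimethylsulfonium methylide (Me3S+ I−, n-BuLi, THF, −10 °C → rt) then opens F3 at CH2 and eliminates to the one-carbon-homologated allylic alcohol, rejoining the route at 9.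

Step 7. The tertiary hydroxyl may be lost by β-elimination through either new ketone, followed by tautomerization to the phenol, or the aldol may cleave, promoted by acetic acid from the oxidant or by the basic wash. The fallback sets out from 16 and stages the oxidation: MnO2 (CH2Cl2, rt) should oxidize only the allylic ring alcohol to (5S)-5-hydroxy-5-[(10Z,13Z)-2-hydroxynonadeca-10,13-dien-1-yl]cyclohex-2-en-1-one F4. A neutral catalytic oxidation (TPAP, NMO, 4 Å MS, CH2Cl2) then converts the remaining side-chain carbinol, rejoining the route at 17 without acid or aqueous base.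

Further compounds
F1 | step 5 | (3S,15Z,18Z)-3-[allyl(dimethyl)silyloxy]-7-(tert-butyldimethylsilyloxy)tetracosa-1,15,18-trien-5-one | C=CC[Si](C)(C)O[C@H](C=C)CC(=O)CC(O[Si](C)(C)C(C)(C)C)CCCCCCC/C=C\C/C=C\CCCCC
F2 | step 3 | lithium (2S)-1-chloro-3-{2-[(10Z,13Z)-2-(tert-butyldimethylsilyloxy)nonadeca-10,13-dien-1-yl]-1,3-dithian-2-yl}propan-2-olate | [Li]O[C@H](CCl)CC2(CC(O[Si](C)(C)C(C)(C)C)CCCCCCC/C=C\C/C=C\CCCCC)SCCCS2
F3 | step 3 | (2S)-2-({2-[(10Z,13Z)-2-(tert-butyldimethylsilyloxy)nonadeca-10,13-dien-1-yl]-1,3-dithian-2-yl}methyl)oxirane | C([C@H]1CO1)C2(CC(O[Si](C)(C)C(C)(C)C)CCCCCCC/C=C\C/C=C\CCCCC)SCCCS2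
F4 | step 7 | (5S)-5-hydroxy-5-[(10Z,13Z)-2-hydroxynonadeca-10,13-dien-1-yl]cyclohex-2-en-1-one | O=C1C=CC[C@](O)(CC(O)CCCCCCC/C=C\C/C=C\CCCCC)C1
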